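**Retrosynthetic overview**

1. Target 22 (5,7,4'-trihydroxy-3,6,8-trimethoxyflavone) ⇐ hydrogenolysis of three benzyl ethers ⇐ 3-O-methylation ⇐ C3 lithiation–borylation–oxidation of the 3-unsubstituted flavone 17.
2. Feature used: C4 is a single carbonyl carbon held between C3 and C4a, the only ring A carbon that carries no oxygen, and O1 sits on the neighbouring C8a. Ring C is therefore cut at C4a–C4, C4–C3 and O1–C2 into 2-iodophenol 12, carbon monoxide 14 and arylacetylene 13.
3. Iodophenol 12 ⇐ 2,6-dimethoxyphenol 1: O-benzylation, then dibromination at the two positions ortho/para to the methoxy groups. The two equivalent bromines are then turned into oxygen one after the other (Br–Li exchange, borate, peroxide) with a benzylation in between, so the future C5 and C8a oxygens are told apart without a statistical monoprotection. Iodine enters last at the only remaining ring C–H (future C4a).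
4. Ring order: rings A and B are bought as arenes; ring C is the only ring made, in step 7.

Key step: step 7

Remark: flavone numbering is used throughout (O1, C2, C3, C4, C4a, C5–C8, C8a; ring B primed). The target is achiral, so no stereocentre has to be set.

**Route**

Step 1
Reactants: 1 2,6-dimethoxyphenol; 2 benzyl bromide
Product: 3 2-(benzyloxy)-1,3-dimethoxybenzene
Conditions: K2CO3, DMF, 60 °C
Reagents that add atoms: none
Why: Williamson ether synthesis; the phenoxide of 1 is alkylated by the reactive benzylic bromide despite its two ortho methoxy groups.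

Step 2
Reactants: 3 2-(benzyloxy)-1,3-dimethoxybenzene
Product: 4 3-(benzyloxy)-1,5-dibromo-2,4-dimethoxybenzene
Conditions: NBS (2.2 equiv), MeCN, 0 °C to 40 °C, dark
Reagents that add atoms: N-bromosuccinimide, O=C1CCC(=O)N1Br
Why: Electrophilic aromatic bromination; each of the two positions taken is ortho to one methoxy group and para to the other, whereas the third position is activated only by the twisted central benzyloxy group, and the symmetry of 3 makes the dibromide a single isomer.

Step 3
Reactants: 4 3-(benzyloxy)-1,5-dibromo-2,4-dimethoxybenzene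
Product: 7 3-(benzyloxy)-5-bromo-2,4-dimethoxyphenol, via aryllithium 5 (not isolated), via lithium aryltrimethoxyborate 6 (not isolated)
Conditions: n-BuLi (1.05 equiv), THF, −78 °C; B(OMe)3, −78 °C to rt; AcOH, 30% H2O2, 0 °C to rt
Reagents that add atoms: n-butyllithium, [Li]CCCC (Li in 5 only); trimethyl borate, COB(OC)OC (boron unit in 6 only); hydrogen peroxide, OO (phenol oxygen of 7)
Why: Bromine–lithium exchange followed by borylation–oxidation; the two bromines are equivalent, exchange with one equivalent of n-BuLi should stop at the monolithio arene (a second exchange on an aryllithium is disfavoured), and peroxide oxidation of the borate moves the aryl group from boron to oxygen.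

Step 4
Reactants: 7 3-(benzyloxy)-5-bromo-2,4-dimethoxyphenol; 2 benzyl bromide
Product: 8 1,3-bis(benzyloxy)-5-bromo-2,4-dimethoxybenzene
Conditions: K2CO3, DMF, rt
Reagents that add atoms: none
Why: Williamson ether synthesis on the single free phenol, which fixes the benzyl group on the future C5 oxygen.

Step 5
Reactants: 8 1,3-bis(benzyloxy)-5-bromo-2,4-dimethoxybenzene
Product: 11 3,5-bis(benzyloxy)-2,4-dimethoxyphenol, via aryllithium 9 (not isolated), via lithium aryltrimethoxyborate 10 (not isolated)
Conditions: n-BuLi (1.1 equiv), THF, −78 °C; B(OMe)3, −78 °C to rt; AcOH, 30% H2O2, 0 °C to rt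
Reagents that add atoms: n-butyllithium, [Li]CCCC (Li in 9 only); trimethyl borate, COB(OC)OC (boron unit in 10 only); hydrogen peroxide, OO (phenol oxygen of 11)
Why: The same bromine–lithium exchange and borylation–oxidation sequence on the remaining bromide; exchange at −78 °C is much faster than deprotonation of the benzyl ethers, and the new hydroxyl is the future C8a–O1 oxygen.

Step 6
Reactants: 11 3,5-bis(benzyloxy)-2,4-dimethoxyphenol
Product: 12 3,5-bis(benzyloxy)-2-iodo-4,6-dimethoxyphenol
Conditions: NIS (1.05 equiv), MeCN, 0 °C, dark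
Reagents that add atoms: N-iodosuccinimide, O=C1CCC(=O)N1I
Why: Electrophilic aromatic iodination; ring A has one C–H left, it is ortho to the free hydroxyl and strongly activated, and the benzyl rings are not activated enough to react.

Step 7
Reactants: 12 3,5-bis(benzyloxy)-2-iodo-4,6-dimethoxyphenol; 13 1-(benzyloxy)-4-ethynylbenzene (1.5 equiv); 14 carbon monoxide
Product: 17 5,7,4'-tris(benzyloxy)-6,8-dimethoxyflavone, via hydroxyaryl ynone 15 (not isolated), via enaminone 16 (not isolated)
Conditions: PdCl2(dppf) (5 mol%; dppf = 1,1'-bis(diphenylphosphino)ferrocene), Et2NH, CO (20 bar), 120 °C, autoclave, no copper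
Reagents that add atoms: diethylamine, CCNCC (its atoms are in intermediate 16 only and leave again on ring closure)
Why: PdCl2(dppf) is reduced in situ to zerovalent palladium, which inserts into the C4a–I bond of 12; CO insertion gives the aroyl–palladium species, and the acetylide formed from 13 and diethylamine is transferred to palladium and reductively eliminated to give ynone 15, which sets C4a–C4 and C4–C3. Diethylamine then adds to the ynone to give enaminone 16, and the C8a phenol oxygen displaces the amine at C2 by addition–elimination, which forms O1–C2 and closes ring C in the 6-endo mode. The closest known reaction type is the palladium-catalysed carbonylative Sonogashira annulation of 2-iodophenols with terminal alkynes to flavones in a secondary amine. No stereocentre is formed. Two selectivities are needed: CO insertion must outrun direct alkynylation (which would lead to a 2-arylbenzofuran) and amine capture of the aroyl–palladium species, for which the CO pressure, the absence of copper and the excess of 13 are chosen; and the phenol oxygen must close at C2 and not by 5-exo attack at C3 (aurone), which prior formation of enaminone 16 should ensure because it makes C2 the electrophilic carbon carrying a leaving group. Because the C4a–I bond sits between OH and OBn on a ring with five oxygen substituents, insertion of palladium is expected to be rate-limiting, which is why the bidentate, electron-rich dppf ligand and 120 °C are specified.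

Step 8
Reactants: 17 5,7,4'-tris(benzyloxy)-6,8-dimethoxyflavone
Product: 20 5,7,4'-tris(benzyloxy)-3-hydroxy-6,8-dimethoxyflavone, via 3-lithioflavone 18 (not isolated), via lithium flavonyltrimethoxyborate 19 (not isolated)
Conditions: LDA (1.3 equiv), THF, −78 °C; B(OMe)3, −78 °C to 0 °C; AcOH, 30% H2O2, 0 °C to rt
Reagents that add atoms: lithium diisopropylamide, CC(C)N([Li])C(C)C (Li in 18 only); trimethyl borate, COB(OC)OC (boron unit in 19 only); hydrogen peroxide, OO (the 3-hydroxyl oxygen of 20)
Why: C3 lithiation of a flavone with LDA followed by borylation–oxidation; C3–H is the only proton LDA can remove at −78 °C (vinylic, next to the C4 carbonyl), and the borate is oxidised under acidic peroxide conditions that the pyranone tolerates.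

Step 9
Reactants: 20 5,7,4'-tris(benzyloxy)-3-hydroxy-6,8-dimethoxyflavone
Product: 21 5,7,4'-tris(benzyloxy)-3,6,8-trimethoxyflavone
Conditions: MeI, K2CO3, acetone, reflux
Reagents that add atoms: iodomethane, CI
Why: Williamson O-methylation of the only free hydroxyl, the acidic enolic 3-OH.

Step 10
Reactants: 21 5,7,4'-tris(benzyloxy)-3,6,8-trimethoxyflavone
Product: 22 5,7,4'-trihydroxy-3,6,8-trimethoxyflavone (target)
Conditions: H2 (1 atm), 10% Pd/C, EtOAc–MeOH, rt
Reagents that add atoms: none
Why: Catalytic hydrogenolysis of the three benzyl aryl ethers; the tetrasubstituted, conjugated C2=C3 bond, the C4 carbonyl and the methyl ethers should be left untouched under these mild conditions.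

**Compound list**

1 | 2,6-dimethoxyphenol | COc1cccc(OC)c1O | starting material
2 | benzyl bromide | BrCc1ccccc1 | starting material
3 | 2-(benzyloxy)-1,3-dimethoxybenzene | COc1cccc(OC)c1OCc1ccccc1 | intermediate
4 | 3-(benzyloxy)-1,5-dibromo-2,4-dimethoxybenzene | COc1c(Br)cc(Br)c(OC)c1OCc1ccccc1 | intermediate
5 | [3-(benzyloxy)-5-bromo-2,4-dimethoxyphenyl]lithium | COc1c([Li])cc(Br)c(OC)c1OCc1ccccc1 | intermediate
6 | lithium [3-(benzyloxy)-5-bromo-2,4-dimethoxyphenyl]trimethoxyborate | [Li+].COc1c([B-](OC)(OC)OC)cc(Br)c(OC)c1OCc1ccccc1 | intermediate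
7 | 3-(benzyloxy)-5-bromo-2,4-dimethoxyphenol | COc1c(O)cc(Br)c(OC)c1OCc1ccccc1 | intermediate
8 | 1,3-bis(benzyloxy)-5-bromo-2,4-dimethoxybenzene | COc1c(Br)cc(OCc2ccccc2)c(OC)c1OCc1ccccc1 | intermediate
9 | [3,5-bis(benzyloxy)-2,4-dimethoxyphenyl]lithium | COc1c([Li])cc(OCc2ccccc2)c(OC)c1OCc1ccccc1 | intermediate
10 | lithium [3,5-bis(benzyloxy)-2,4-dimethoxyphenyl]trimethoxyborate | [Li+].COc1c([B-](OC)(OC)OC)cc(OCc2ccccc2)c(OC)c1OCc1ccccc1 | intermediate
11 | 3,5-bis(benzyloxy)-2,4-dimethoxyphenol | COc1c(O)cc(OCc2ccccc2)c(OC)c1OCc1ccccc1 | intermediate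
12 | 3,5-bis(benzyloxy)-2-iodo-4,6-dimethoxyphenol | COc1c(O)c(I)c(OCc2ccccc2)c(OC)c1OCc1ccccc1 | intermediate
13 | 1-(benzyloxy)-4-ethynylbenzene | C#Cc1ccc(OCc2ccccc2)cc1 | starting material
14 | carbon monoxide | [C-]#[O+] | starting material
15 | 1-[2,4-bis(benzyloxy)-6-hydroxy-3,5-dimethoxyphenyl]-3-[4-(benzyloxy)phenyl]prop-2-yn-1-one | COc1c(O)c(C(=O)C#Cc2ccc(OCc3ccccc3)cc2)c(OCc2ccccc2)c(OC)c1OCc1ccccc1 | intermediate
16 | (E)-1-[2,4-bis(benzyloxy)-6-hydroxy-3,5-dimethoxyphenyl]-3-[4-(benzyloxy)phenyl]-3-(diethylamino)prop-2-en-1-one | COc1c(O)c(C(=O)/C=C(\c2ccc(OCc3ccccc3)cc2)N(CC)CC)c(OCc2ccccc2)c(OC)c1OCc1ccccc1 | intermediate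
17 | 5,7,4'-tris(benzyloxy)-6,8-dimethoxyflavone | COc1c(OCc2ccccc2)c(OC)c2oc(-c3ccc(OCc4ccccc4)cc3)cc(=O)c2c1OCc1ccccc1 | intermediate
18 | [5,7,4'-tris(benzyloxy)-6,8-dimethoxyflavon-3-yl]lithium | COc1c(OCc2ccccc2)c(OC)c2oc(-c3ccc(OCc4ccccc4)cc3)c([Li])c(=O)c2c1OCc1ccccc1 | intermediate
19 | lithium [5,7,4'-tris(benzyloxy)-6,8-dimethoxyflavon-3-yl]trimethoxyborate | [Li+].COc1c(OCc2ccccc2)c(OC)c2oc(-c3ccc(OCc4ccccc4)cc3)c([B-](OC)(OC)OC)c(=O)c2c1OCc1ccccc1 | intermediate
20 | 5,7,4'-tris(benzyloxy)-3-hydroxy-6,8-dimethoxyflavone | COc1c(OCc2ccccc2)c(OC)c2oc(-c3ccc(OCc4ccccc4)cc3)c(O)c(=O)c2c1OCc1ccccc1 | intermediate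
21 | 5,7,4'-tris(benzyloxy)-3,6,8-trimethoxyflavone | COc1c(OCc2ccccc2)c(OC)c2oc(-c3ccc(OCc4ccccc4)cc3)c(OC)c(=O)c2c1OCc1ccccc1 | intermediate
22 | 5,7,4'-trihydroxy-3,6,8-trimethoxyflavone | COc1c(O)c(OC)c2oc(-c3ccc(O)cc3)c(OC)c(=O)c2c1O | target

**Step count and risks**

Total step count: 10. Longest linear sequence: 10 steps (1 to 22).

Steps most likely to fail:

1. Step 7. Palladium insertion into the crowded, electron-rich C4a–I bond may be so slow that hydrodeiodination, capture of the aroyl–palladium species by diethylamine, or alkynylation without CO insertion take over. The fallback sets out from phenol 11 and builds the same three bonds of ring C by polar chemistry without palladium or CO. Magnesium-mediated ortho-formylation (MgCl2, Et3N, paraformaldehyde, MeCN, reflux) places the future C4 carbon on the only free ring position and should give 2,4-bis(benzyloxy)-6-hydroxy-3,5-dimethoxybenzaldehyde F1. The lithium acetylide of 13 (n-BuLi, THF, −78 °C to 0 °C, 2.5 equiv, the first equivalent being consumed by the phenol) adds to the aldehyde to give racemic 1-[2,4-bis(benzyloxy)-6-hydroxy-3,5-dimethoxyphenyl]-3-[4-(benzyloxy)phenyl]prop-2-yn-1-ol F2. MnO2 in CH2Cl2 oxidises this to ynone 15, here isolated, and Et2NH in EtOH at rt takes 15 through enaminone 16 to flavone 17, where the route resumes at step 8.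

2. Step 8. The 3-lithio species may open ring C by expelling the C8a phenoxide if the temperature rises before the borate is formed, or deprotonation may be incomplete or stray to a benzylic position. The fallback sets out from flavone 17 and oxidises the C2=C3 bond instead of deprotonating C3. Dimethyldioxirane in acetone–CH2Cl2 at 0 °C should give racemic 5,7,4'-tris(benzyloxy)-6,8-dimethoxyflavone 2,3-epoxide F3. Catalytic p-TsOH in CH2Cl2 then opens the epoxide at C2, and loss of the C3 proton gives flavonol 20, where the route resumes at step 9.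

3. Step 6. The electrophilic iodine source may oxidise the very electron-rich phenol (oxidative loss of a methyl group towards a quinone) instead of substituting the ring. The fallback sets out from phenol 11 and introduces iodine through an aryllithium. MOMCl and i-Pr2NEt in CH2Cl2 give 1,3-bis(benzyloxy)-2,4-dimethoxy-5-(methoxymethoxy)benzene F4. Directed ortho-metalation with n-BuLi in THF at 0 °C at the C–H between the two oxygen donors, then I2 at −78 °C, gives 1,3-bis(benzyloxy)-4-iodo-2,6-dimethoxy-5-(methoxymethoxy)benzene F5. HCl in MeOH at rt removes the methoxymethyl group and returns iodophenol 12, where the route resumes at step 7.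

**Further compounds**

F1 | step 7 | 2,4-bis(benzyloxy)-6-hydroxy-3,5-dimethoxybenzaldehyde | COc1c(O)c(C=O)c(OCc2ccccc2)c(OC)c1OCc1ccccc1
F2 | step 7 | racemic 1-[2,4-bis(benzyloxy)-6-hydroxy-3,5-dimethoxyphenyl]-3-[4-(benzyloxy)phenyl]prop-2-yn-1-ol | COc1c(O)c(C(O)C#Cc2ccc(OCc3ccccc3)cc2)c(OCc2ccccc2)c(OC)c1OCc1ccccc1
F3 | step 8 | racemic 5,7,4'-tris(benzyloxy)-6,8-dimethoxyflavone 2,3-epoxide (cis-fused; one enantiomer drawn) | O=C1c2c(OCc3ccccc3)c(OC)c(OCc3ccccc3)c(OC)c2O[C@@]4(c5ccc(OCc6ccccc6)cc5)O[C@@H]14
F4 | step 6 | 1,3-bis(benzyloxy)-2,4-dimethoxy-5-(methoxymethoxy)benzene | COCOc1cc(OCc2ccccc2)c(OC)c(OCc2ccccc2)c1OC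
F5 | step 6 | 1,3-bis(benzyloxy)-4-iodo-2,6-dimethoxy-5-(methoxymethoxy)benzene | COCOc1c(I)c(OCc2ccccc2)c(OC)c(OCc2ccccc2)c1OC
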